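# Proposed synthesis of tricetin 3'-sulfate

## The problem

Tricetin 3'-sulfate is a flavone: a 4-pyranone (ring C) fused to a benzene ring with hydroxyls on C5 and C7 (ring A), carrying at C2 a ring B with oxygens on C3', C4' and C5', one outer oxygen of which is a sulfate monoester. There is no stereocenter, so the task is one of regiochemistry and protecting-group logic, not of stereocontrol. Five phenolic oxygens are present and exactly one must be sulfated, namely an outer hydroxyl of the symmetric ring B. It has to be told apart from its two ring B neighbours, of which the C4' hydroxyl is the more acidic, and from the reactive C7 hydroxyl. The aryl sulfate is the fragile group: acid hydrolyses it, Lewis acids strip it, and every intermediate that carries it is a polar salt, so it must come late and be followed only by neutral chemistry. The pyranone is the second sensitive site, because hard nucleophiles can add to C2 and open ring C. One structural feature simplifies the skeleton: C5, C7 and C8a, the three oxygen-bearing carbons of ring A, are ortho, para and ortho to the carbon that bears the C4 carbonyl, so each of these C–O bonds can be made by addition–elimination on a carbonyl-activated fluoroarene. Ring B has the oxygen pattern of gallic acid, in which bridging two adjacent hydroxyls necessarily leaves an outer one free.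

## Retrosynthesis

**Target 14 to 13.** The last operation cuts four O–C bonds: the two benzyl ether bonds on O5 and O7 and the two ketal bonds on O4' and O5' of the protected sulfate 13. Hydrogenolysis is preferred to end groups removed by protic or Lewis acid, because it is the one global deprotection that an aryl sulfate survives. Compound 13 is larger than 14, but everything in it except the sulfate falls in a single neutral step. The forward reaction must cleave three benzylic-type groups without reducing C2=C3 and without solvolysing the S–O bond.

**13 to 12.** The S–O bond is cut. Sulfating the free pentaphenol would give mixtures, so the position of the sulfate is fixed by the protecting-group pattern: the phenol 12 has a single hydroxyl, at C3'. The forward reaction only has to sulfate a phenol flanked by a ketal oxygen.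

**12 to 11.** No skeletal bond is cut; O3' is masked as a methoxymethyl (MOM) ether in 11. This group must survive a Grignard reagent, a lithium enolate, fluoride and an alkoxide, which excludes esters and silyl ethers, and it must leave before the benzyl ethers and the ketal do. An acetal cleaved by mild acid fits. The forward step is asked to be selective against the diphenylmethylene ketal.

**11 to 9 and 10.** The C5–O and C7–O bonds are cut, giving the difluoroflavone 9 and benzyl alcohol 10. Both carbons are activated by the C4 carbonyl, and the oxygens arrive already benzylated, so no separate protection of ring A is needed. Carrying benzyloxy groups through the ring closure instead would require an acid chloride that is not commercial and would make the closure slower. Fluorine serves twice: as activator in the ring closure and as leaving group here. The forward reaction must exchange both fluorides without benzyloxide destroying the pyranone.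

**9 to 6 and 7, through 8.** This is the central disconnection: O1–C8a and C3–C4 are cut, leading to the ring B methyl ketone 6 and commercial 2,4,6-trifluorobenzoyl chloride 7 by way of the 1,3-diketone 8. The classical flavone closures cut O1–C2 instead. They need a ring A ketone with one free ortho hydroxyl and two protected ones, and they end with hot acid or an oxidant, which the MOM ether and ketal on ring B would not tolerate. The chosen cut uses base only, joins two fragments of similar size and forms ring C in the same operation. The forward reaction needs C-acylation of the enolate and ring closure through oxygen.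

**6 to 4, through 5.** The acyl–methyl bond is cut. The ketone 6 comes from the ester 4 by way of the N-methoxy-N-methylamide 5, which stops the addition of a methyl Grignard reagent at the ketone stage. Direct addition to the ester would run on to the tertiary alcohol.

**4 to 3 to 1 and 2.** The MOM ether and then the ketal are removed, leading to methyl gallate 1 and dichlorodiphenylmethane 2. The two ketal C–O bonds are the cut that desymmetrises ring B. Only adjacent hydroxyls of 1 can be bridged, both adjacent pairs give the same compound 3, and the hydroxyl left over is an outer one, the future sulfate position. The forward reaction is a known high-temperature ketalisation.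

## Roads not taken

**Alternative 1:** Ring B would be made instead of bought, by cutting C1'–C6' and C2'–C3'.
- **Key step.** 3,4-Bis(benzyloxy)furan (A2) adds as a diene across the triple bond of 5,7-bis(benzyloxy)-2-ethynylchromen-4-one (A1). Acid then opens the oxygen bridge, so the former furan oxygen becomes the C3' hydroxyl of 5,7-bis(benzyloxy)-2-[3,4-bis(benzyloxy)-5-hydroxyphenyl]chromen-4-one (A3).
- **Merits.** A3 has exactly one free phenol, in the right place, as a direct result of the bond construction. Every other oxygen carries benzyl, so A3 needs only sulfation and one hydrogenolysis. There is no third protecting-group class and no counterpart to the acid-selective step 6. In this respect the alternative is better than the chosen plan.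
- **Weak points.** A benzene ring is built that gallic acid supplies with the correct oxygens already in place. Neither A1 nor A2 is commercial, and each needs a sequence of its own of about four steps. The alkyne of A1 is activated only as a substituent on a vinylogous ester, so the cycloaddition with an electron-rich, acid-sensitive furan would need heat, where furan adducts revert. The bridge must also open in one direction only: ionisation has to occur at the bridgehead next to the flavone-bearing carbon for the hydroxyl to end up meta to the flavone bond. That rests on a modest electronic bias, and the wrong mode would place the hydroxyl ortho to the biaryl bond.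
- **Comparison.** Against the cleaner end game of this road, the chosen plan sets a ring B precursor reached in three steps from methyl gallate 1 with unambiguous regiochemistry, and a flavone-forming step whose two partners are one commercial and one short-sequence compound.

**Alternative 2:** Rings A and C would both come from an open chain, by cutting C4a–C5 and O1–C2.
- **Key step.** Methyl 9-[7-(methoxymethoxy)-2,2-diphenyl-1,3-benzodioxol-5-yl]-3,5,7,9-tetraoxononanoate (A4) would be folded with Mg(OMe)2, so that its C6 methylene acylates the ester carbon, and then dehydrated in warm acetic acid. The product is 5,7-dihydroxy-2-[7-(methoxymethoxy)-2,2-diphenyl-1,3-benzodioxol-5-yl]chromen-4-one (A5).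
- **Merits.** A4 could be assembled from the same ring B ester 4. Two rings form in one operation. No fluorinated reagent and no substitution on a finished pyranone is needed, so the risk of step 5 does not arise. If the folding were clean the step count would be about the same.
- **Weak points.** A4 is a polyenolised, unstable compound made with several equivalents of strong base. The mode of closure is not secured by the substrate: aldol-type closure onto a ketone carbon and closure through an enol oxygen compete with the Claisen-type closure. The warm acetic acid also threatens the MOM ether. A5 is less advanced than it looks, because its C5 and C7 hydroxyls must be benzylated before O3' can be unmasked and sulfated.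
- **Comparison.** In the chosen plan ring A is a prefabricated arene whose regiochemistry is fixed by the ortho and para relationship to one carbonyl, and the benzyl groups arrive in the step that makes the C–O bonds.

**Alternative 3:** Ring A would be built by cycloaddition, by cutting C4a–C5 and C8–C8a.
- **Key step.** 1-Methoxy-1,3-bis(trimethylsilyloxy)buta-1,3-diene (A7) adds to the C5=C6 bond of 2-[7-(allyloxy)-2,2-diphenyl-1,3-benzodioxol-5-yl]-5-bromopyran-4-one (A6). Loss of HBr and methanol then aromatises the new ring to 5,7-dihydroxy-2-[7-(allyloxy)-2,2-diphenyl-1,3-benzodioxol-5-yl]chromen-4-one (A8).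
- **Merits.** The polarity of both partners fixes the regiochemistry: the nucleophilic CH2 terminus of A7 bonds to the carbon next to the ring oxygen. The bromine is a built-in leaving group for aromatisation. A7 is two silylations away from a commercial β-keto ester. The allyl ether on O3' is removed with a zerovalent palladium catalyst and is therefore more cleanly orthogonal to ketal and benzyl than the MOM ether of the chosen route; this is a real advantage.
- **Weak points.** A6 has to be made from the ring B ketone by building the pyranone and brominating it selectively at C5, several steps that the chosen plan replaces by one. The C5=C6 bond of a 4-pyranone is part of a vinylogous ester and a poor dienophile, while A7 is sensitive to moisture and acid. A8 again has free C5 and C7 hydroxyls that need benzylation.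
- **Comparison.** The chosen plan takes ring A with its three heteroatom positions from a commercial acid chloride, forms no carbocycle, and protects O5 and O7 in the step that creates them. It pays for this with the less orthogonal MOM group.

Key step: step 4

Assumption: the aryl sulfate is drawn as the free hydrogen sulfate, as in the target; in practice 13 and 14 would be handled as sodium salts, and the acid form of 14 set free at the end by a short pass through a sulfonic acid resin at 0 °C.

## Route

Step 1
Reactants: 1 methyl gallate; 2 dichlorodiphenylmethane
Product: 3 methyl 7-hydroxy-2,2-diphenyl-1,3-benzodioxole-5-carboxylate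
Conditions: neat (or Ph2O), 180 °C, under N2 with removal of HCl
Reagents that add atoms: none
Why: Ketalisation of a catechol by a gem-dichloride (double O-alkylation with loss of two HCl); only adjacent hydroxyls can close the five-membered dioxole, and in the symmetric gallate either adjacent pair gives the same product, so the hydroxyl that stays free is necessarily an outer one.

Step 2
Reactants: 3 methyl 7-hydroxy-2,2-diphenyl-1,3-benzodioxole-5-carboxylate
Product: 4 methyl 7-(methoxymethoxy)-2,2-diphenyl-1,3-benzodioxole-5-carboxylate
Conditions: MOMCl, iPr2NEt, CH2Cl2, 0 °C to rt
Reagents that add atoms: chloromethyl methyl ether (MOMCl), COCCl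
Why: Williamson-type O-alkylation of the single phenol with an α-chloro ether under amine base; the resulting acetal is inert to the organomagnesium, enolate and alkoxide steps that follow.

Step 3
Reactants: 4 methyl 7-(methoxymethoxy)-2,2-diphenyl-1,3-benzodioxole-5-carboxylate
Product: 6 1-[7-(methoxymethoxy)-2,2-diphenyl-1,3-benzodioxol-5-yl]ethanone, via N-methoxy-N-methylamide 5 (not isolated)
Conditions: MeNH(OMe)·HCl (1.5 equiv), iPrMgCl (3.0 equiv), THF, −20 °C; then MeMgBr (2.5 equiv), −20 to 0 °C; aq NH4Cl
Reagents that add atoms: N,O-dimethylhydroxylamine hydrochloride, CNOC.Cl (atoms present in 5 only); methylmagnesium bromide, C[Mg]Br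
Why: The magnesium amide formed from the hydroxylamine salt and iPrMgCl converts the ester into amide 5 (aminolysis), and MeMgBr then adds only once because the five-membered magnesium chelate of the tetrahedral adduct persists until work-up (Weinreb ketone synthesis). All iPrMgCl is consumed in making the magnesium amide, and the acetal and ketal do not react with Grignard reagents.

Step 4
Reactants: 6 1-[7-(methoxymethoxy)-2,2-diphenyl-1,3-benzodioxol-5-yl]ethanone; 7 2,4,6-trifluorobenzoyl chloride
Product: 9 5,7-difluoro-2-[7-(methoxymethoxy)-2,2-diphenyl-1,3-benzodioxol-5-yl]chromen-4-one, via trifluorophenyl 1,3-diketone 8 (not isolated)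
Conditions: LiN(SiMe3)2 (2.2 equiv), THF, −78 °C; 7 (1.05 equiv), −78 to 0 °C; AcOH quench, concentrate; K2CO3, DMF, 60 °C
Reagents that add atoms: none
Why: LiN(SiMe3)2 converts the methyl ketone 6 into its lithium enolate, which attacks the acid chloride 7 through carbon (Claisen-type C-acylation, bond C3–C4); the second equivalent of base at once turns the more acidic 1,3-diketone 8 into its chelated enolate, which shields it from a second acylation. After the acetic acid quench and change of solvent, K2CO3 in DMF regenerates the diketone enolate, and the oxygen on the ring B side adds to an ortho C–F carbon of the trifluorophenyl ring to give an anionic sigma-complex stabilised by the ketone and the other two fluorines; loss of fluoride forms bond O1–C8a and closes ring C. The ring closure is an intramolecular nucleophilic aromatic substitution, formally a 6-exo-trig addition to the arene C8a=C8 bond followed by elimination of fluoride. The closest known reaction type is the one-pot synthesis of flavones and 4-quinolones from ketone enolates and 2-fluorobenzoyl chlorides. No stereocenter is formed. Two selectivities are needed: C- over O-acylation, favoured by the lithium counter-ion, the low temperature and the excess of base over 7, and closure through oxygen, secured by ring size, since attack by the central carbon or by the other oxygen would give a four-membered ring. The two ortho fluorines are equivalent, so only one product can form, and the fluorines left on C5 and C7 remain activated by the C4 carbonyl for step 5.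

Step 5
Reactants: 9 5,7-difluoro-2-[7-(methoxymethoxy)-2,2-diphenyl-1,3-benzodioxol-5-yl]chromen-4-one; 10 benzyl alcohol
Product: 11 5,7-bis(benzyloxy)-2-[7-(methoxymethoxy)-2,2-diphenyl-1,3-benzodioxol-5-yl]chromen-4-one
Conditions: 10 (3 equiv), NaH (3 equiv), THF, 0 °C; then 9, DMF, 0 to 60 °C; AcOH quench
Reagents that add atoms: none
Why: Twofold nucleophilic aromatic substitution (addition–elimination): C7 is para and C5 ortho to the carbon bearing the C4 carbonyl, so both sigma-complexes are carbonyl-stabilised, and fluoride is the best leaving group for this mechanism. The MOM ether and ketal do not react with alkoxide, and pyranone opened by reversible addition of benzyloxide at C2 should re-close on the acidic quench.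

Step 6
Reactants: 11 5,7-bis(benzyloxy)-2-[7-(methoxymethoxy)-2,2-diphenyl-1,3-benzodioxol-5-yl]chromen-4-one
Product: 12 5,7-bis(benzyloxy)-2-(7-hydroxy-2,2-diphenyl-1,3-benzodioxol-5-yl)chromen-4-one
Conditions: HCl (2 M in MeOH), THF, 40 °C, stopped at full conversion
Reagents that add atoms: none
Why: Acid-catalysed transacetalisation of the formaldehyde acetal to dimethoxymethane. The MOM group has a basic alkyl oxygen and ionises to an unhindered oxocarbenium ion, whereas the cyclic ketal has only weakly basic aryl oxygens and re-closes after ionisation, so the phenol should be freed before the ketal or the benzyl ethers are affected.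

Step 7
Reactants: 12 5,7-bis(benzyloxy)-2-(7-hydroxy-2,2-diphenyl-1,3-benzodioxol-5-yl)chromen-4-one
Product: 13 6-[5,7-bis(benzyloxy)-4-oxochromen-2-yl]-2,2-diphenyl-1,3-benzodioxol-4-yl hydrogen sulfate
Conditions: SO3·pyridine (5 equiv), pyridine, 50 °C; aq NaHCO3
Reagents that add atoms: sulfur trioxide–pyridine complex, O=S(=O)=O.c1ccncc1
Why: O-Sulfation of a phenol by transfer of SO3 from its amine complex; 12 has a single hydroxyl, so the site of sulfation is fixed by the protecting-group pattern and not by reagent selectivity, and the basic medium protects the new sulfate from solvolysis.

Step 8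
Reactants: 13 6-[5,7-bis(benzyloxy)-4-oxochromen-2-yl]-2,2-diphenyl-1,3-benzodioxol-4-yl hydrogen sulfate
Product: 14 tricetin 3'-sulfate, 5-(5,7-dihydroxy-4-oxochromen-2-yl)-2,3-dihydroxyphenyl hydrogen sulfate
Conditions: H2 (1 atm), 10% Pd/C, THF/MeOH, rt; then sulfonic acid resin (H+ form), 0 °C
Reagents that add atoms: none
Why: Hydrogenolysis of benzylic C–O bonds: the two benzyl ethers give toluene and the doubly benzylic diaryl ketal gives diphenylmethane, under neutral conditions that leave the S–O ester intact. The cross-conjugated C2=C3 bond of a flavone is reduced much more slowly than benzylic ethers are cleaved, so the reaction is stopped when debenzylation is complete.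

## Compound list

1 | methyl gallate | COC(=O)c1cc(O)c(O)c(O)c1 | starting material
2 | dichlorodiphenylmethane | ClC(Cl)(c1ccccc1)c1ccccc1 | starting material
3 | methyl 7-hydroxy-2,2-diphenyl-1,3-benzodioxole-5-carboxylate | COC(=O)c1cc(O)c2OC(c3ccccc3)(c3ccccc3)Oc2c1 | intermediate
4 | methyl 7-(methoxymethoxy)-2,2-diphenyl-1,3-benzodioxole-5-carboxylate | COCOc1cc(C(=O)OC)cc2OC(c3ccccc3)(c3ccccc3)Oc12 | intermediate
5 | N-methoxy-7-(methoxymethoxy)-N-methyl-2,2-diphenyl-1,3-benzodioxole-5-carboxamide | COCOc1cc(C(=O)N(C)OC)cc2OC(c3ccccc3)(c3ccccc3)Oc12 | intermediate
6 | 1-[7-(methoxymethoxy)-2,2-diphenyl-1,3-benzodioxol-5-yl]ethanone | CC(=O)c1cc(OCOC)c2OC(c3ccccc3)(c3ccccc3)Oc2c1 | intermediate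
7 | 2,4,6-trifluorobenzoyl chloride | O=C(Cl)c1c(F)cc(F)cc1F | starting material
8 | 1-[7-(methoxymethoxy)-2,2-diphenyl-1,3-benzodioxol-5-yl]-3-(2,4,6-trifluorophenyl)propane-1,3-dione | O=C(CC(=O)c1c(F)cc(F)cc1F)c1cc(OCOC)c2OC(c3ccccc3)(c3ccccc3)Oc2c1 | intermediate
9 | 5,7-difluoro-2-[7-(methoxymethoxy)-2,2-diphenyl-1,3-benzodioxol-5-yl]chromen-4-one | O=c1cc(-c2cc(OCOC)c3OC(c4ccccc4)(c4ccccc4)Oc3c2)oc2cc(F)cc(F)c12 | intermediate
10 | benzyl alcohol | OCc1ccccc1 | starting material
11 | 5,7-bis(benzyloxy)-2-[7-(methoxymethoxy)-2,2-diphenyl-1,3-benzodioxol-5-yl]chromen-4-one | O=c1cc(-c2cc(OCOC)c3OC(c4ccccc4)(c4ccccc4)Oc3c2)oc2cc(OCc3ccccc3)cc(OCc3ccccc3)c12 | intermediate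
12 | 5,7-bis(benzyloxy)-2-(7-hydroxy-2,2-diphenyl-1,3-benzodioxol-5-yl)chromen-4-one | O=c1cc(-c2cc(O)c3OC(c4ccccc4)(c4ccccc4)Oc3c2)oc2cc(OCc3ccccc3)cc(OCc3ccccc3)c12 | intermediate
13 | 6-[5,7-bis(benzyloxy)-4-oxochromen-2-yl]-2,2-diphenyl-1,3-benzodioxol-4-yl hydrogen sulfate | O=c1cc(-c2cc(OS(=O)(=O)O)c3OC(c4ccccc4)(c4ccccc4)Oc3c2)oc2cc(OCc3ccccc3)cc(OCc3ccccc3)c12 | intermediate
14 | tricetin 3'-sulfate, 5-(5,7-dihydroxy-4-oxochromen-2-yl)-2,3-dihydroxyphenyl hydrogen sulfate | O=c1cc(-c2cc(O)c(O)c(OS(=O)(=O)O)c2)oc2cc(O)cc(O)c12 | target

## Step count and risks

Total step count: 8. Longest linear sequence: 8 steps, from methyl gallate 1 to 14.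

**Step 4 (key step).** The enolate may be acylated on oxygen, the first-formed diketone may be acylated a second time, or the amide base may attack the acid chloride or an activated C–F position before the enolate does. In the second stage, displacement of the para fluorine by dimethylamine from DMF could compete if the temperature is raised much above 60 °C. The fallback replaces the acylation by an aldol addition followed by oxidation. It sets out from 6. The lithium enolate of 6 is added to commercial 2,4,6-trifluorobenzaldehyde at −78 °C, which can only react at carbon and consumes one equivalent of base. This gives the racemic β-hydroxy ketone 3-hydroxy-1-[7-(methoxymethoxy)-2,2-diphenyl-1,3-benzodioxol-5-yl]-3-(2,4,6-trifluorophenyl)propan-1-one (F1). Oxidation of F1 with Dess–Martin periodinane in CH2Cl2 gives the diketone 8, where the route is rejoined; closure with K2CO3 in DMF then leads to 9 as in step 4.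

**Step 5.** The exchange may stop after the first fluoride, because the new benzyloxy group donates into the C4 carbonyl and weakens the activation of the second position. The forcing needed to complete it may let benzyloxide add to C2 and cleave the opened diketone irreversibly. The fallback finishes the second exchange with a weakly basic α-effect nucleophile. It sets out from 9. One equivalent of NaOCH2Ph in DMF at 0 °C displaces the fluoride para to the carbonyl, which is expected to be the more reactive one, to give the monoether 7-(benzyloxy)-5-fluoro-2-[7-(methoxymethoxy)-2,2-diphenyl-1,3-benzodioxol-5-yl]chromen-4-one (F2). Treatment of F2 with acetohydroxamic acid and K2CO3 in DMSO at 80 °C then replaces the remaining ortho fluoride by O-arylation and fragmentation of the O-aryl hydroxamate, giving the phenol 7-(benzyloxy)-5-hydroxy-2-[7-(methoxymethoxy)-2,2-diphenyl-1,3-benzodioxol-5-yl]chromen-4-one (F3). Benzylation of the chelated C5 hydroxyl of F3 with benzyl bromide and K2CO3 in DMF at 60 °C returns to the route at 11.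

**Step 6.** Loss of the diphenylmethylene ketal alongside the MOM group is the main danger, with acid cleavage of the peri C5 benzyl ether as a lesser one. The fallback gives up the selectivity and uses the symmetry of ring B a second time. It sets out from 11. Both the acetal and the ketal are removed on purpose with HCl in aqueous MeOH/THF at 50 °C, giving the triol 5,7-bis(benzyloxy)-2-(3,4,5-trihydroxyphenyl)chromen-4-one (F4). The ketal is then put back by treating F4 with dichlorodiphenylmethane 2 and K2CO3 in MeCN under argon. As in the ketalisation of methyl gallate 1, only adjacent hydroxyls of F4 can be bridged and both pairs are equivalent, so the only ketal that can form is 12, where the route is rejoined.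

**Step 7.** Sulfation of a hindered, weakly nucleophilic phenol may stay incomplete, and the sulfate may be lost by acid-catalysed solvolysis while the amphiphilic salt is isolated. The fallback carries the sulfate in protected, neutral form. It sets out from 12. Treatment with 2,2,2-trichloroethyl chlorosulfate, NEt3 and DMAP in THF gives the sulfate diester 6-[5,7-bis(benzyloxy)-4-oxochromen-2-yl]-2,2-diphenyl-1,3-benzodioxol-4-yl 2,2,2-trichloroethyl sulfate (F5), which can be purified on silica. Transfer hydrogenolysis of F5 with Pd/C and ammonium formate in MeOH removes the benzyl ethers, the ketal and the trichloroethyl group in one operation. This rejoins the route at 14, which is obtained as its ammonium salt and converted to the acid form as stated in the assumption. The same buffered conditions would also serve if the hydrogen atmosphere of step 8 reduced the C2=C3 bond.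

## Further compounds

F1 | step 4 | 3-hydroxy-1-[7-(methoxymethoxy)-2,2-diphenyl-1,3-benzodioxol-5-yl]-3-(2,4,6-trifluorophenyl)propan-1-one (racemic) | OC(CC(=O)c1cc(OCOC)c2OC(c3ccccc3)(c3ccccc3)Oc2c1)c1c(F)cc(F)cc1F
F2 | step 5 | 7-(benzyloxy)-5-fluoro-2-[7-(methoxymethoxy)-2,2-diphenyl-1,3-benzodioxol-5-yl]chromen-4-one | O=c1cc(-c2cc(OCOC)c3OC(c4ccccc4)(c4ccccc4)Oc3c2)oc2cc(OCc3ccccc3)cc(F)c12
F3 | step 5 | 7-(benzyloxy)-5-hydroxy-2-[7-(methoxymethoxy)-2,2-diphenyl-1,3-benzodioxol-5-yl]chromen-4-one | O=c1cc(-c2cc(OCOC)c3OC(c4ccccc4)(c4ccccc4)Oc3c2)oc2cc(OCc3ccccc3)cc(O)c12
F4 | step 6 | 5,7-bis(benzyloxy)-2-(3,4,5-trihydroxyphenyl)chromen-4-one | O=c1cc(-c2cc(O)c(O)c(O)c2)oc2cc(OCc3ccccc3)cc(OCc3ccccc3)c12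
F5 | step 7 | 6-[5,7-bis(benzyloxy)-4-oxochromen-2-yl]-2,2-diphenyl-1,3-benzodioxol-4-yl 2,2,2-trichloroethyl sulfate | O=c1cc(-c2cc(OS(=O)(=O)OCC(Cl)(Cl)Cl)c3OC(c4ccccc4)(c4ccccc4)Oc3c2)oc2cc(OCc3ccccc3)cc(OCc3ccccc3)c12
A1 | alternative 1 | 5,7-bis(benzyloxy)-2-ethynylchromen-4-one | C#Cc1cc(=O)c2c(OCc3ccccc3)cc(OCc3ccccc3)cc2o1
A2 | alternative 1 | 3,4-bis(benzyloxy)furan | c1occ(OCc2ccccc2)c1OCc1ccccc1
A3 | alternative 1 | 5,7-bis(benzyloxy)-2-[3,4-bis(benzyloxy)-5-hydroxyphenyl]chromen-4-one | O=c1cc(-c2cc(O)c(OCc3ccccc3)c(OCc3ccccc3)c2)oc2cc(OCc3ccccc3)cc(OCc3ccccc3)c12
A4 | alternative 2 | methyl 9-[7-(methoxymethoxy)-2,2-diphenyl-1,3-benzodioxol-5-yl]-3,5,7,9-tetraoxononanoate | COC(=O)CC(=O)CC(=O)CC(=O)CC(=O)c1cc(OCOC)c2OC(c3ccccc3)(c3ccccc3)Oc2c1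
A5 | alternative 2 | 5,7-dihydroxy-2-[7-(methoxymethoxy)-2,2-diphenyl-1,3-benzodioxol-5-yl]chromen-4-one | O=c1cc(-c2cc(OCOC)c3OC(c4ccccc4)(c4ccccc4)Oc3c2)oc2cc(O)cc(O)c12
A6 | alternative 3 | 2-[7-(allyloxy)-2,2-diphenyl-1,3-benzodioxol-5-yl]-5-bromopyran-4-one | O=c1cc(-c2cc(OCC=C)c3OC(c4ccccc4)(c4ccccc4)Oc3c2)occ1Br
A7 | alternative 3 | 1-methoxy-1,3-bis(trimethylsilyloxy)buta-1,3-diene (geometry of the C1=C2 bond not defined) | COC(O[Si](C)(C)C)=CC(=C)O[Si](C)(C)C
A8 | alternative 3 | 5,7-dihydroxy-2-[7-(allyloxy)-2,2-diphenyl-1,3-benzodioxol-5-yl]chromen-4-one | O=c1cc(-c2cc(OCC=C)c3OC(c4ccccc4)(c4ccccc4)Oc3c2)oc2cc(O)cc(O)c12
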